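## The problem

The target is (2R,3S,4R)-4-{2-[(2R,3S)-3,7-dihydroxychroman-2-yl]-4,5-dihydroxyphenyl}-2-(4-hydroxyphenyl)chroman-3,7-diol. It is built from two 2,3-trans-flavan-3-ols that share one catechol ring. Ring E is the aryl group on C4 of the upper unit (ring A, ring B, upper pyran) and also the 2-aryl group of the lower unit (ring D, lower pyran), and its two points of attachment are ortho to each other. The bond from ring E to C2' therefore sits at a ring E carbon flanked by the bulky C4 substituent, and an intermolecular Friedel–Crafts union would have to compete with the far more nucleophilic resorcinol-type ring A. There are five stereocentres in two sets: C2, C3 and C4 of the upper pyran, all-trans (2R,3S,4R), and C2' and C3' of the lower pyran, trans (2'R,3'S). Within each set one centre can control the others (C2 directs additions at C3 and C4 to the face anti to ring B; C3' biases a ring closure at C2' towards trans), but the flat ring E insulates the sets from each other, so each needs its own source of absolute configuration. Six phenols, two of them a catechol, exclude oxidants and strong base late in the route, and the benzylic ring bonds C2–O1 and C2'–O1', each para to an oxygen, ionise under strong acid. The enabling feature is that the C3 hydroxyl is trans-diequatorial (gauche) to ring E on C4, so that O3–C3–C4–C(ring E)–C(ring E) is a five-atom chain ending at the ring E carbon that must carry C2'. That carbon is para to a ring E oxygen, and C2' is a benzylic carbon bearing oxygen; an oxocarbenium ion on O3 can therefore deliver C2' to exactly this carbon through a six-membered ring, and the para-alkoxybenzylic C2'–O3 bond formed can later be exchanged for the C2'–O1' bond of the target.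

## Retrosynthesis

Protecting groups (26 ⇒ 25 ⇒ 24). The last bonds cut are five O–benzyl bonds and one O–acetyl bond. Benzyl ethers on ring B, ring A, ring E (two) and O3' are preferred to methyl or silyl ethers because hydrogenolysis is neutral and non-oxidising, which a catechol-bearing hexaphenol needs. 25 is the pentabenzyl ether of 26 with the C3 hydroxyl and the ring D phenol already free; 24 is its C3 acetate, a trace of the ring switch. The forward steps must spare the benzylic ring bonds C2–O1 and C2'–O1', and the deacetylation must not epimerise C2 or C2', which is safe while the phenols para to them are still benzylated.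

Lower pyran (24 ⇒ 23 ⇒ 22). The O1'–C2' bond is cut, with C2' as a benzylic electrophile (bromide 23) and O1' as a ring D phenoxide masked as a silyl ether; C2' is then reconnected to O3 of the upper unit, which gives isochroman 22. Cutting here, and not at C4'–C4a' or at the C2'–ring E bond, lets C2' arrive already attached to ring E. 22 is no smaller than 24, but the difficult C–C bond is now part of a six-membered ring that can be closed intramolecularly. The forward switch asks that an acyl bromide open the para-alkoxybenzylic C2'–O3 bond irreversibly (O3 ends as a non-nucleophilic acetate) and that the phenoxide freed by fluoride close the chroman 2,3-trans. Both ring D oxygens carry the same silyl group, because only the ortho one can reach C2' and the para one is the free C7' phenol of 26.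

Isochroman (22 ⇒ 12 + 20). Two bonds at C2' are cut, the one to ring E and the one to O3. This returns C2' to the aldehyde carbon of 20 and ring E to the unsubstituted 3,4-bis(benzyloxy)phenyl group of the tetrabenzyl flavan-3-ol 12. The neighbouring choice, an intermolecular Friedel–Crafts reaction of a C2' cation with 12, would go to ring A and, within ring E, away from the hindered carbon; the tether through O3 removes both problems. The cut halves the molecule: 12 carries the three upper stereocentres, 20 carries C3' and ring D. The forward reaction must generate an oxocarbenium ion from a hindered secondary alcohol, close at the ring E carbon para to a benzyloxy group, and leave C2–O1 and the epimerisable C3' untouched. The configuration formed at C2' is provisional.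

Upper flavan-3-ol (12 ⇒ 10 ⇒ 6 + 7). The C3–O and C4–H bonds are cut together (hydroboration–oxidation of flav-3-ene 10), then the C4–ring E bond (addition of the aryl Grignard reagent from 7 to flavanone 6, then dehydration). Direct arylation of a flavan-3,4-diol with a catechol diether was set aside, because that arene is a poor nucleophile and ring A of a second molecule would win. 6 has one stereocentre, C2, which must control C3 and C4: syn addition of B–H anti to ring B gives the all-trans array. The forward steps must not enolise 6, since its enolate opens to a chalcone and C2 is lost.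

Flavanone (6 ⇒ 4 + 5; 4 ⇒ 2 ⇒ 1). The C2–ring B bond is cut to chromone 4 and boronic acid 5, so that C2 is set by a catalyst; the obvious neighbour, cyclisation of a 2'-hydroxychalcone, has no comparably general asymmetric version. 4 is flat and comes from 1 in two steps (4'-O-benzylation to 2, then one-carbon annulation).

Aldehyde (20 ⇒ 19 ⇒ 18 ⇒ 17 ⇒ 14 + 15; 14 ⇒ 13). After adjustment of oxidation level (19) and protecting groups (18, 17), the C4'–ring D bond is cut to aryl bromide 14 and the chiral-pool epoxide 15, whose stereocentre becomes C3'. A dihydroxylation- or aldol-based construction of C3' would need a further asymmetric step and a deoxygenation at C4'. 14 is the bis-silyl ether of 13. The forward sequence asks for epoxide opening at CH2, an O-benzylation without protecting-group migration (hence trityl on the primary oxygen and triisopropylsilyl on the phenols), and an oxidation that does not epimerise the α-benzyloxy aldehyde.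

## Roads not taken

Alternative 1: Baeyer–Villiger ring expansion. The upper pyran is cut at O1–C8a and O1–C2. A 3-arylindan-1-one A1, whose aryl group is ring E already carrying the protected lower flavan, would be treated with a buffered peracid so that the aromatic carbon migrates and oxygen is inserted between the carbonyl carbon and ring A, giving the 4-arylchroman-2-one A2. Its merit is that C4 is a defined stereocentre from the start and no hydroboration has to choose a face. For this target it has three weak points. The migrating carbon is meta to the ring A benzyloxy group, so migration is not accelerated while four other electron-rich rings are exposed to the peracid. A2 still lacks ring B and the C3 hydroxyl, which costs an enolate hydroxylation, an aryl addition to the lactone and a hemiketal reduction of uncertain selectivity at C2. And A1 presupposes the ring E–C2' bond without offering a way to make it. In control of C4 this road is at least as good as the chosen plan. The chosen plan sets against it a shorter sequence, a C2 centre fixed by a catalyst before C3 and C4 are built on it, and a solution for the ring E–C2' bond.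

Alternative 2: epoxide–arene cyclisation. The lower pyran is cut at C4'–C4a'. In the aryl glycidyl ether A3 the ring D oxygen is already bonded to C2'; mild acid (a fluorinated alcohol or a catalytic Lewis acid) would let ring D attack the terminal epoxide carbon in a 6-endo Friedel–Crafts closure, leaving the epoxide oxygen as the C3' hydroxyl of A4. The closure is stereospecific, so C2' and C3' are both fixed in an open-chain precursor and no ring switch is needed. In this respect it is better than the chosen plan, which sets C2' in a closure biased only by a chair-like transition state. Its weak points lie before the key step: A3 needs an aryl ether at a para-alkoxybenzylic carbon of defined configuration, where substitution tends to pass through the cation; ring D can also react at the carbon between its two oxygens; and the ring E–C2' bond must again exist already. The chosen plan sets against the better control of C2' that it forms this bond with the help of the upper unit itself and joins two fragments of equal size late.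

Alternative 3: ortho-quinone methide cycloaddition. The upper pyran is cut at O1–C2 and C3–C4. The o-hydroxybenzhydrol A5 (ring A phenol, carbinol carbon C4, ring E with the lower flavan attached) would be ionised by a chiral phosphoric acid to its o-quinone methide, which would add the (E)-styrylboronate A6 across O1 and C4 to give A7, with boron on C3 as a masked hydroxyl. This is the most convergent road: one step builds the ring and all three upper stereocentres, and A7 is two steps (oxidation with retention, hydrogenolysis) from 26, fewer than the chosen plan needs after its key step. Against it stand the low nucleophilicity of an alkenylboronate towards an o-quinone methide whose terminus is shielded by the ortho-substituted ring E, the need for one catalyst to control the face and the all-trans sense and to override the resident stereocentres of the lower unit, and again the ring E–C2' bond inside A5. The chosen plan is longer after its key step but builds each upper stereocentre by substrate control of a well-understood kind.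

Key step: step 11

Remark on the chemistry: (R)-t-BuPyOx is taken to deliver the (2S)-flavanone 6, by analogy with the facial sense of this catalyst on cyclic enones; should the sense be the opposite, the (S)-ligand is used and nothing else changes.

Step 1
Reactants: 1 2',4'-dihydroxyacetophenone
Product: 2 1-[4-(benzyloxy)-2-hydroxyphenyl]ethan-1-one
Conditions: BnBr (1.05 equiv), K2CO3, acetone, reflux
Reagents that add atoms: benzyl bromide, BrCc1ccccc1
Why: Williamson etherification; the 2'-hydroxyl is tied up in a hydrogen bond to the ketone, so the 4'-hydroxyl should react selectively.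

Step 2
Reactants: 2 1-[4-(benzyloxy)-2-hydroxyphenyl]ethan-1-one
Product: 4 7-(benzyloxy)-4H-chromen-4-one, via enaminone 3 (not isolated)
Conditions: Me2NCH(OMe)2, toluene, 100 °C; then conc. HCl, CH2Cl2, 40 °C
Reagents that add atoms: N,N-dimethylformamide dimethyl acetal, COC(OC)N(C)C
Why: Condensation of the methyl ketone with the amide acetal gives the enaminone, and acid closes the pyranone by conjugate addition of the phenol and loss of dimethylamine (standard chromone annulation).

Step 3
Reactants: 4 7-(benzyloxy)-4H-chromen-4-one; 5 4-(benzyloxy)phenylboronic acid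
Product: 6 (2S)-7-(benzyloxy)-2-[4-(benzyloxy)phenyl]chroman-4-one
Conditions: Pd(OCOCF3)2 (5 mol %), (R)-t-BuPyOx (6 mol %), NH4PF6 (30 mol %), H2O (5 equiv), ClCH2CH2Cl, 60 °C
Reagents that add atoms: none
Why: Palladium-catalysed asymmetric conjugate addition of an arylboronic acid to a chromone (transmetallation, face-selective insertion of C2=C3 into the aryl–palladium bond, protonolysis of the palladium enolate); the tert-butyl group of the pyridine–oxazoline ligand selects the face and should set C2 as (S).

Step 4
Reactants: 6 (2S)-7-(benzyloxy)-2-[4-(benzyloxy)phenyl]chroman-4-one; 7 4-bromo-1,2-bis(benzyloxy)benzene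
Product: 10 (2S)-7-(benzyloxy)-2-[4-(benzyloxy)phenyl]-4-[3,4-bis(benzyloxy)phenyl]-2H-chromene, via arylmagnesium bromide 8 (not isolated), via tertiary carbinol 9 (not isolated)
Conditions: 7, Mg, THF, 40 °C; then 6, LaCl3·2LiCl (1 equiv), THF, 0 °C; then PPTS (cat.), CH2Cl2, rt
Reagents that add atoms: none
Why: Grignard 1,2-addition to the ketone, the lanthanum salt suppressing enolisation and with it the retro-oxa-Michael opening that would racemise C2; the doubly benzylic tertiary carbinol then loses water under mild acid (E1) to the conjugated flav-3-ene, C3 being the only carbon that can lose a proton.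

Step 5
Reactants: 10 (2S)-7-(benzyloxy)-2-[4-(benzyloxy)phenyl]-4-[3,4-bis(benzyloxy)phenyl]-2H-chromene
Product: 12 (2R,3S,4R)-7-(benzyloxy)-2-[4-(benzyloxy)phenyl]-4-[3,4-bis(benzyloxy)phenyl]chroman-3-ol, via alkylborane 11 (not isolated)
Conditions: BH3·THF, THF, 0 °C → rt; then NaOH, H2O2, H2O, 0 °C
Reagents that add atoms: hydrogen peroxide, OO
Why: Hydroboration–oxidation; boron adds to C3, the unsubstituted end of the 1,1-diarylalkene, and B–H adds syn from the face anti to ring B on C2, so that after oxidation with retention the C3 hydroxyl is trans to ring B and ring E on C4 is trans to the hydroxyl (2R,3S,4R).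

Step 6
Reactants: 13 4-bromoresorcinol
Product: 14 1-bromo-2,4-bis(triisopropylsilyloxy)benzene
Conditions: TIPSCl (2.4 equiv), imidazole, DMF, rt
Reagents that add atoms: chlorotriisopropylsilane, CC(C)[Si](Cl)(C(C)C)C(C)C
Why: Silylation of both phenols; one group for both avoids any regioselective protection, because only the ortho oxygen can later reach C2'.

Step 7
Reactants: 14 1-bromo-2,4-bis(triisopropylsilyloxy)benzene; 15 (S)-glycidyl trityl ether
Product: 17 (2S)-1-[2,4-bis(triisopropylsilyloxy)phenyl]-3-(trityloxy)propan-2-ol, via arylmagnesium bromide 16 (not isolated)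
Conditions: 14, Mg, THF, 50 °C; then 15, CuI (10 mol %), THF, −30 → 0 °C
Reagents that add atoms: none
Why: Copper-catalysed SN2 opening of a terminal epoxide by an aryl Grignard reagent at the CH2 carbon; the stereocentre of the chiral-pool epoxide is not touched and becomes C3' (S).

Step 8
Reactants: 17 (2S)-1-[2,4-bis(triisopropylsilyloxy)phenyl]-3-(trityloxy)propan-2-ol
Product: 18 (2S)-2-(benzyloxy)-1-[2,4-bis(triisopropylsilyloxy)phenyl]-3-(trityloxy)propane
Conditions: NaH, BnBr, Bu4NI (cat.), THF, 0 °C → rt
Reagents that add atoms: benzyl bromide, BrCc1ccccc1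
Why: Williamson etherification of the secondary alkoxide; trityl and triisopropylsilyl ethers are chosen because neither should migrate to the alkoxide.

Step 9
Reactants: 18 (2S)-2-(benzyloxy)-1-[2,4-bis(triisopropylsilyloxy)phenyl]-3-(trityloxy)propane
Product: 19 (2S)-2-(benzyloxy)-3-[2,4-bis(triisopropylsilyloxy)phenyl]propan-1-ol
Conditions: p-TsOH·H2O (10 mol %), MeOH/CH2Cl2, rt
Reagents that add atoms: none
Why: Acid-catalysed SN1 methanolysis of the trityl ether; aryl triisopropylsilyl ethers and the benzyl ether are stable to catalytic acid at room temperature.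

Step 10
Reactants: 19 (2S)-2-(benzyloxy)-3-[2,4-bis(triisopropylsilyloxy)phenyl]propan-1-ol
Product: 20 (2S)-2-(benzyloxy)-3-[2,4-bis(triisopropylsilyloxy)phenyl]propanal
Conditions: Dess–Martin periodinane, CH2Cl2, 0 °C → rt; used crude
Reagents that add atoms: none
Why: Dess–Martin oxidation of the primary alcohol under neutral conditions, under which the α-benzyloxy aldehyde should not epimerise; it is used at once.

Step 11
Reactants: 12 (2R,3S,4R)-7-(benzyloxy)-2-[4-(benzyloxy)phenyl]-4-[3,4-bis(benzyloxy)phenyl]chroman-3-ol; 20 (2S)-2-(benzyloxy)-3-[2,4-bis(triisopropylsilyloxy)phenyl]propanal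
Product: 22 trans-fused isochroman in which C2' (R) links O3 to the ring E carbon para to a benzyloxy group and bears the (1S)-1-(benzyloxy)-2-[2,4-bis(triisopropylsilyloxy)phenyl]ethyl chain, via mixed hemiacetal 21 (not isolated)
Conditions: TMSOTf (0.3 equiv), 4 Å MS, CH2Cl2 (0.02 M), −78 → −20 °C
Reagents that add atoms: none
Why: The secondary C3 hydroxyl of 12 adds to aldehyde 20 to give hemiacetal 21, which TMSOTf silylates and ionises to an oxocarbenium ion on O3; ring E, held next to it on C4, attacks this ion with its carbon ortho to C4 and para to a benzyloxy group, and loss of a proton gives 22. The closest known reaction type is the oxa-Pictet–Spengler cyclisation of 2-arylethanols with aldehydes to 1-substituted isochromans, which is also known for flavan-3-ols condensing through O3 onto a neighbouring catechol ring. The one ring closed is the isochroman pyran (O3, C3, C4, two ring E carbons, C2'), formed in a 6-endo-trig Friedel–Crafts closure on the oxocarbenium carbon; it is trans-fused to the upper pyran because O3 and ring E are trans-diequatorial in 12. The one new stereocentre, C2', is controlled by the ring: the side chain should take the pseudo-equatorial position of a chair-like transition state, cis to the C3–C2 ring bond, which gives (R); this centre is provisional, since step 12 breaks its bond to O3 again. Regioselectivity within ring E rests on the para-benzyloxy group and on the open approach to that carbon, the other ortho carbon being wedged between C4 and a benzyloxy group. Chemoselectivity over the more nucleophilic ring A rests on the tether: the only ring A carbon within reach, C5, is meta to both ring A oxygens, and high dilution disfavours intermolecular attack. Ring D cannot compete either, because the only ring D carbon within reach is meta to both of its oxygens and its silyl ethers are bulky. Low temperature and a substoichiometric amount of the silyl triflate should keep the C2–O1 bond and the α-benzyloxy stereocentre C3' intact.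

Step 12
Reactants: 22 trans-fused isochroman in which C2' (R) links O3 to the ring E carbon para to a benzyloxy group and bears the (1S)-1-(benzyloxy)-2-[2,4-bis(triisopropylsilyloxy)phenyl]ethyl chain
Product: 24 (2R,3S,4R)-7-(benzyloxy)-2-[4-(benzyloxy)phenyl]-4-{4,5-bis(benzyloxy)-2-[(2R,3S)-3-(benzyloxy)-7-hydroxychroman-2-yl]phenyl}chroman-3-yl acetate, via benzylic bromide 23 (not isolated)
Conditions: AcBr (3 equiv), ZnBr2 (10 mol %), CH2Cl2, −20 → 0 °C; evaporate; then TBAF (3 equiv), THF, −40 → 0 °C
Reagents that add atoms: acetyl bromide, CC(Br)=O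
Why: Acyl bromide cleavage of a cyclic benzylic ether: acylation of the dialkyl ether oxygen O3 makes it a leaving group, the para-benzyloxy group of ring E lets bromide take its place at C2', and O3 ends as an acetate that cannot close back. Fluoride then frees both ring D phenoxides; the ortho one displaces the labile benzylic bromide in a 6-exo-tet Williamson closure whose chair-like transition state, with ring E and the C3' benzyloxy group equatorial, should give the 2,3-trans chroman (2'R), while the para one becomes the free C7' phenol on work-up.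

Step 13
Reactants: 24 (2R,3S,4R)-7-(benzyloxy)-2-[4-(benzyloxy)phenyl]-4-{4,5-bis(benzyloxy)-2-[(2R,3S)-3-(benzyloxy)-7-hydroxychroman-2-yl]phenyl}chroman-3-yl acetate
Product: 25 (2R,3S,4R)-7-(benzyloxy)-2-[4-(benzyloxy)phenyl]-4-{4,5-bis(benzyloxy)-2-[(2R,3S)-3-(benzyloxy)-7-hydroxychroman-2-yl]phenyl}chroman-3-ol
Conditions: K2CO3, MeOH/THF, rt
Reagents that add atoms: none
Why: Base-catalysed transesterification removes the C3 acetate; C2 and C2' cannot epimerise through quinone methides because the phenols para to them are still benzylated.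

Step 14
Reactants: 25 (2R,3S,4R)-7-(benzyloxy)-2-[4-(benzyloxy)phenyl]-4-{4,5-bis(benzyloxy)-2-[(2R,3S)-3-(benzyloxy)-7-hydroxychroman-2-yl]phenyl}chroman-3-ol
Product: 26 (2R,3S,4R)-4-{2-[(2R,3S)-3,7-dihydroxychroman-2-yl]-4,5-dihydroxyphenyl}-2-(4-hydroxyphenyl)chroman-3,7-diol
Conditions: H2 (1 atm), Pd(OH)2/C, THF/MeOH, rt
Reagents that add atoms: none
Why: Hydrogenolysis of the four aryl benzyl ethers and the C3' benzyl ether; the ring bonds C2–O1 and C2'–O1' of flavans are known to survive these conditions, and the neutral medium spares the catechol.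

## Compound list

1 | 2',4'-dihydroxyacetophenone | CC(=O)c1ccc(O)cc1O | starting material
2 | 1-[4-(benzyloxy)-2-hydroxyphenyl]ethan-1-one | CC(=O)c1ccc(OCc2ccccc2)cc1O | intermediate
3 | (E)-1-[4-(benzyloxy)-2-hydroxyphenyl]-3-(dimethylamino)prop-2-en-1-one (enaminone, not isolated) | CN(C)/C=C/C(=O)c1ccc(OCc2ccccc2)cc1O | intermediate
4 | 7-(benzyloxy)-4H-chromen-4-one | O=c1ccoc2cc(OCc3ccccc3)ccc12 | intermediate
5 | 4-(benzyloxy)phenylboronic acid | OB(O)c1ccc(OCc2ccccc2)cc1 | starting material
6 | (2S)-7-(benzyloxy)-2-[4-(benzyloxy)phenyl]chroman-4-one | O=C1C[C@@H](c2ccc(OCc3ccccc3)cc2)Oc2cc(OCc3ccccc3)ccc12 | intermediate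
7 | 4-bromo-1,2-bis(benzyloxy)benzene | Brc1ccc(OCc2ccccc2)c(OCc2ccccc2)c1 | starting material
8 | [3,4-bis(benzyloxy)phenyl]magnesium bromide (not isolated) | Br[Mg]c1ccc(OCc2ccccc2)c(OCc2ccccc2)c1 | intermediate
9 | (2S)-7-(benzyloxy)-2-[4-(benzyloxy)phenyl]-4-[3,4-bis(benzyloxy)phenyl]chroman-4-ol, both C4 epimers (not isolated) | OC1(c2ccc(OCc3ccccc3)c(OCc3ccccc3)c2)C[C@@H](c2ccc(OCc3ccccc3)cc2)Oc2cc(OCc3ccccc3)ccc12 | intermediate
10 | (2S)-7-(benzyloxy)-2-[4-(benzyloxy)phenyl]-4-[3,4-bis(benzyloxy)phenyl]-2H-chromene | C1(c2ccc(OCc3ccccc3)c(OCc3ccccc3)c2)=C[C@@H](c2ccc(OCc3ccccc3)cc2)Oc2cc(OCc3ccccc3)ccc12 | intermediate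
11 | C3 alkylborane of 12 (BH2 in place of the C3 hydroxyl, same spatial arrangement; not isolated) | c1ccccc1COc1ccc(cc1)[C@H]1Oc2cc(OCc3ccccc3)ccc2[C@@H](c2ccc(OCc3ccccc3)c(OCc3ccccc3)c2)[C@@H]1B | intermediate
12 | (2R,3S,4R)-7-(benzyloxy)-2-[4-(benzyloxy)phenyl]-4-[3,4-bis(benzyloxy)phenyl]chroman-3-ol | c1ccccc1COc1ccc(cc1)[C@H]1Oc2cc(OCc3ccccc3)ccc2[C@@H](c2ccc(OCc3ccccc3)c(OCc3ccccc3)c2)[C@@H]1O | intermediate
13 | 4-bromoresorcinol (4-bromobenzene-1,3-diol) | Oc1ccc(Br)c(O)c1 | starting material
14 | 1-bromo-2,4-bis(triisopropylsilyloxy)benzene | CC(C)[Si](Oc1ccc(Br)c(O[Si](C(C)C)(C(C)C)C(C)C)c1)(C(C)C)C(C)C | intermediate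
15 | (S)-glycidyl trityl ether, (2S)-2-[(trityloxy)methyl]oxirane | C(OC[C@H]1OC1)(c1ccccc1)(c1ccccc1)c1ccccc1 | starting material
16 | [2,4-bis(triisopropylsilyloxy)phenyl]magnesium bromide (not isolated) | Br[Mg]c1ccc(O[Si](C(C)C)(C(C)C)C(C)C)cc1O[Si](C(C)C)(C(C)C)C(C)C | intermediate
17 | (2S)-1-[2,4-bis(triisopropylsilyloxy)phenyl]-3-(trityloxy)propan-2-ol | O[C@H](COC(c1ccccc1)(c1ccccc1)c1ccccc1)Cc1ccc(O[Si](C(C)C)(C(C)C)C(C)C)cc1O[Si](C(C)C)(C(C)C)C(C)C | intermediate
18 | (2S)-2-(benzyloxy)-1-[2,4-bis(triisopropylsilyloxy)phenyl]-3-(trityloxy)propane | c1ccccc1CO[C@H](COC(c1ccccc1)(c1ccccc1)c1ccccc1)Cc1ccc(O[Si](C(C)C)(C(C)C)C(C)C)cc1O[Si](C(C)C)(C(C)C)C(C)C | intermediate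
19 | (2S)-2-(benzyloxy)-3-[2,4-bis(triisopropylsilyloxy)phenyl]propan-1-ol | OC[C@@H](OCc1ccccc1)Cc1ccc(O[Si](C(C)C)(C(C)C)C(C)C)cc1O[Si](C(C)C)(C(C)C)C(C)C | intermediate
20 | (2S)-2-(benzyloxy)-3-[2,4-bis(triisopropylsilyloxy)phenyl]propanal | O=C[C@@H](OCc1ccccc1)Cc1ccc(O[Si](C(C)C)(C(C)C)C(C)C)cc1O[Si](C(C)C)(C(C)C)C(C)C | intermediate
21 | mixed hemiacetal of 12 and 20: (2S)-2-(benzyloxy)-3-[2,4-bis(triisopropylsilyloxy)phenyl]-1-{[(2R,3S,4R)-7-(benzyloxy)-2-[4-(benzyloxy)phenyl]-4-[3,4-bis(benzyloxy)phenyl]chroman-3-yl]oxy}propan-1-ol, both epimers at C1 (not isolated) | c1ccccc1COc1ccc(cc1)[C@H]1Oc2cc(OCc3ccccc3)ccc2[C@@H](c2ccc(OCc3ccccc3)c(OCc3ccccc3)c2)[C@@H]1OC(O)[C@@H](OCc1ccccc1)Cc1ccc(O[Si](C(C)C)(C(C)C)C(C)C)cc1O[Si](C(C)C)(C(C)C)C(C)C | intermediate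
22 | trans-fused isochroman: the (2R,3S,4R) flavan of 12 in which O3 and the ring E carbon ortho to C4 and para to a benzyloxy group are both bonded to C2'; C2' is (R), its hydrogen cis to the C3 hydrogen, and carries the (1S)-1-(benzyloxy)-2-[2,4-bis(triisopropylsilyloxy)phenyl]ethyl group | c1ccccc1COc1ccc(cc1)[C@H]1Oc2cc(OCc3ccccc3)ccc2[C@H]2c3cc(OCc4ccccc4)c(OCc4ccccc4)cc3[C@H]([C@@H](OCc3ccccc3)Cc3ccc(O[Si](C(C)C)(C(C)C)C(C)C)cc3O[Si](C(C)C)(C(C)C)C(C)C)O[C@H]12 | intermediate
23 | (2R,3S,4R)-7-(benzyloxy)-2-[4-(benzyloxy)phenyl]-4-{4,5-bis(benzyloxy)-2-[(2S)-2-(benzyloxy)-1-bromo-3-[2,4-bis(triisopropylsilyloxy)phenyl]propyl]phenyl}chroman-3-yl acetate, both epimers at the bromide carbon (not isolated) | c1ccccc1COc1ccc(cc1)[C@H]1Oc2cc(OCc3ccccc3)ccc2[C@@H](c2cc(OCc3ccccc3)c(OCc3ccccc3)cc2C(Br)[C@@H](OCc2ccccc2)Cc2ccc(O[Si](C(C)C)(C(C)C)C(C)C)cc2O[Si](C(C)C)(C(C)C)C(C)C)[C@@H]1OC(C)=O | intermediate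
24 | (2R,3S,4R)-7-(benzyloxy)-2-[4-(benzyloxy)phenyl]-4-{4,5-bis(benzyloxy)-2-[(2R,3S)-3-(benzyloxy)-7-hydroxychroman-2-yl]phenyl}chroman-3-yl acetate | c1ccccc1COc1ccc(cc1)[C@H]1Oc2cc(OCc3ccccc3)ccc2[C@@H](c2cc(OCc3ccccc3)c(OCc3ccccc3)cc2[C@H]2Oc3cc(O)ccc3C[C@@H]2OCc2ccccc2)[C@@H]1OC(C)=O | intermediate
25 | (2R,3S,4R)-7-(benzyloxy)-2-[4-(benzyloxy)phenyl]-4-{4,5-bis(benzyloxy)-2-[(2R,3S)-3-(benzyloxy)-7-hydroxychroman-2-yl]phenyl}chroman-3-ol | c1ccccc1COc1ccc(cc1)[C@H]1Oc2cc(OCc3ccccc3)ccc2[C@@H](c2cc(OCc3ccccc3)c(OCc3ccccc3)cc2[C@H]2Oc3cc(O)ccc3C[C@@H]2OCc2ccccc2)[C@@H]1O | intermediate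
26 | (2R,3S,4R)-4-{2-[(2R,3S)-3,7-dihydroxychroman-2-yl]-4,5-dihydroxyphenyl}-2-(4-hydroxyphenyl)chroman-3,7-diol | Oc1ccc([C@H]2Oc3cc(O)ccc3[C@@H](c3cc(O)c(O)cc3[C@H]3Oc4cc(O)ccc4C[C@@H]3O)[C@@H]2O)cc1 | target

## Step count and risks

Total: 14 steps. Longest linear sequence: 9 steps (steps 1–5, then 11–14; the branch through steps 6–10 is of the same length).

Step 11 (key step). The most likely failure is an unfavourable hemiacetal equilibrium for the hindered secondary alcohol. The aldehyde would then be consumed by other paths: loss of benzyl alcohol from the α-benzyloxy oxocarbenium ion, or intermolecular attack of ring A of a second molecule. The fallback forms the O3–C2' bond first and generates the same cation from a stable precursor. It sets out from 20 and 12. NaClO2/NaH2PO4/2-methyl-2-butene oxidises 20 to (2S)-2-(benzyloxy)-3-[2,4-bis(triisopropylsilyloxy)phenyl]propanoic acid F1. DCC/DMAP esterifies O3 of 12 with it to give the C3 ester F2. i-Bu2AlH at −78 °C followed by Ac2O, pyridine and DMAP traps the aluminium hemiacetal as the α-acetoxy ether F3. BF3·OEt2 or TMSOTf at −78 °C then ionises the acetate to the oxocarbenium ion, which closes on ring E, and the route is rejoined at 22.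

Step 12. Two processes may fail. The first is loss of chemoselectivity in the ring opening: the upper C2–O1 bond is also a para-alkoxybenzylic C–O bond, although on a much less basic aryl ether oxygen, and the C3' benzyl ether is also a dialkyl-type ether. The second is erosion of trans selectivity if the phenoxide captures a free C2' cation. An exchange of the C3' benzyl ether for an acetate would be harmless, since steps 13 and 14 remove either group. The fallback opens the ether with a soft nucleophile and closes the chroman in a separate, silver-promoted step, with no acylating agent present during the opening. It sets out from 22. BF3·OEt2 and phenylmethanethiol at −20 °C cleave the C2'–O3 bond by thiolysis to the benzyl thioether with a free C3 hydroxyl F4. Ac2O/pyridine caps O3 as the thioether acetate F5. TBAF buffered with AcOH removes both silyl groups to give the resorcinol thioether F6. AgBF4 in THF at 0 °C activates the thioether, the ortho phenol closes the chroman, and the route is rejoined at 24.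

Step 5. The C3 borane is β to the ring oxygen O1, so β-elimination with opening of the pyran may compete before oxidation, and facial selectivity on a trisubstituted alkene flanked by two aryl groups may be incomplete. The fallback replaces hydroboration by dihydroxylation and ionic deoxygenation and sets out from 10. OsO4 (cat.)/NMO adds from the face anti to ring B to give the 3,4-cis-diol F7. Et3SiH/BF3·OEt2 at −78 °C ionises the tertiary, doubly benzylic C4 hydroxyl and delivers hydride to the cation along the axial trajectory that leaves ring E equatorial, which returns the route to 12.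

Step 3. The 7-alkoxy group makes the chromone a poorer acceptor, so conversion may be low, and prolonged heating may erode the enantiomeric purity of the flavanone through reversible ring opening. The fallback gives up catalytic C–C bond formation for a resolution and sets out from 2. KOH/EtOH condensation with 4-(benzyloxy)benzaldehyde gives the chalcone F8. NaOAc in refluxing EtOH cyclises it to the racemic flavanone F9. Asymmetric transfer hydrogenation with RuCl(p-cymene)(TsDPEN) and HCO2H/Et3N, in the enantiomeric form of the catalyst that reduces the (2R)-ketone faster, converts that enantiomer into the cis-flavan-4-ol F10 and leaves the (2S)-ketone, so the route is rejoined at 6 at the cost of half the material.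

## Further compounds

F1 | step 11 | (2S)-2-(benzyloxy)-3-[2,4-bis(triisopropylsilyloxy)phenyl]propanoic acid | OC(=O)[C@@H](OCc1ccccc1)Cc1ccc(O[Si](C(C)C)(C(C)C)C(C)C)cc1O[Si](C(C)C)(C(C)C)C(C)C
F2 | step 11 | (2R,3S,4R)-7-(benzyloxy)-2-[4-(benzyloxy)phenyl]-4-[3,4-bis(benzyloxy)phenyl]chroman-3-yl (2S)-2-(benzyloxy)-3-[2,4-bis(triisopropylsilyloxy)phenyl]propanoate | c1ccccc1COc1ccc(cc1)[C@H]1Oc2cc(OCc3ccccc3)ccc2[C@@H](c2ccc(OCc3ccccc3)c(OCc3ccccc3)c2)[C@@H]1OC(=O)[C@@H](OCc1ccccc1)Cc1ccc(O[Si](C(C)C)(C(C)C)C(C)C)cc1O[Si](C(C)C)(C(C)C)C(C)C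
F3 | step 11 | α-acetoxy ether: (2S)-2-(benzyloxy)-3-[2,4-bis(triisopropylsilyloxy)phenyl]-1-{[(2R,3S,4R)-7-(benzyloxy)-2-[4-(benzyloxy)phenyl]-4-[3,4-bis(benzyloxy)phenyl]chroman-3-yl]oxy}propyl acetate, both epimers at C1 | c1ccccc1COc1ccc(cc1)[C@H]1Oc2cc(OCc3ccccc3)ccc2[C@@H](c2ccc(OCc3ccccc3)c(OCc3ccccc3)c2)[C@@H]1OC(OC(C)=O)[C@@H](OCc1ccccc1)Cc1ccc(O[Si](C(C)C)(C(C)C)C(C)C)cc1O[Si](C(C)C)(C(C)C)C(C)C
F4 | step 12 | (2R,3S,4R)-7-(benzyloxy)-2-[4-(benzyloxy)phenyl]-4-{4,5-bis(benzyloxy)-2-[(2S)-2-(benzyloxy)-1-(benzylsulfanyl)-3-[2,4-bis(triisopropylsilyloxy)phenyl]propyl]phenyl}chroman-3-ol, both epimers at the sulfur-bearing carbon | c1ccccc1COc1ccc(cc1)[C@H]1Oc2cc(OCc3ccccc3)ccc2[C@@H](c2cc(OCc3ccccc3)c(OCc3ccccc3)cc2C(SCc2ccccc2)[C@@H](OCc2ccccc2)Cc2ccc(O[Si](C(C)C)(C(C)C)C(C)C)cc2O[Si](C(C)C)(C(C)C)C(C)C)[C@@H]1O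
F5 | step 12 | C3 acetate of F4 | c1ccccc1COc1ccc(cc1)[C@H]1Oc2cc(OCc3ccccc3)ccc2[C@@H](c2cc(OCc3ccccc3)c(OCc3ccccc3)cc2C(SCc2ccccc2)[C@@H](OCc2ccccc2)Cc2ccc(O[Si](C(C)C)(C(C)C)C(C)C)cc2O[Si](C(C)C)(C(C)C)C(C)C)[C@@H]1OC(C)=O
F6 | step 12 | (2R,3S,4R)-7-(benzyloxy)-2-[4-(benzyloxy)phenyl]-4-{4,5-bis(benzyloxy)-2-[(2S)-2-(benzyloxy)-1-(benzylsulfanyl)-3-(2,4-dihydroxyphenyl)propyl]phenyl}chroman-3-yl acetate | c1ccccc1COc1ccc(cc1)[C@H]1Oc2cc(OCc3ccccc3)ccc2[C@@H](c2cc(OCc3ccccc3)c(OCc3ccccc3)cc2C(SCc2ccccc2)[C@@H](OCc2ccccc2)Cc2ccc(O)cc2O)[C@@H]1OC(C)=O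
F7 | step 5 | (2R,3R,4S)-7-(benzyloxy)-2-[4-(benzyloxy)phenyl]-4-[3,4-bis(benzyloxy)phenyl]chroman-3,4-diol (3,4-cis-diol, both hydroxyls trans to ring B) | c1ccccc1COc1ccc(cc1)[C@H]1Oc2cc(OCc3ccccc3)ccc2[C@@](O)(c2ccc(OCc3ccccc3)c(OCc3ccccc3)c2)[C@@H]1O
F8 | step 3 | (E)-1-[4-(benzyloxy)-2-hydroxyphenyl]-3-[4-(benzyloxy)phenyl]prop-2-en-1-one | O=C(/C=C/c1ccc(OCc2ccccc2)cc1)c1ccc(OCc2ccccc2)cc1O
F9 | step 3 | racemic 7-(benzyloxy)-2-[4-(benzyloxy)phenyl]chroman-4-one | O=C1CC(c2ccc(OCc3ccccc3)cc2)Oc2cc(OCc3ccccc3)ccc12
F10 | step 3 | (2R,4R)-7-(benzyloxy)-2-[4-(benzyloxy)phenyl]chroman-4-ol (cis, removed by chromatography) | O[C@@H]1C[C@H](c2ccc(OCc3ccccc3)cc2)Oc2cc(OCc3ccccc3)ccc12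
A1 | alternative 1 | 3-arylindan-1-one with 6-benzyloxy group, the aryl group being ring E with the protected lower flavan | O=C1C[C@H](c2cc(OCc3ccccc3)c(OCc3ccccc3)cc2[C@H]2Oc3cc(OCc4ccccc4)ccc3C[C@@H]2OCc2ccccc2)c2ccc(OCc3ccccc3)cc12
A2 | alternative 1 | 4-aryl-7-(benzyloxy)chroman-2-one | O=C1C[C@H](c2cc(OCc3ccccc3)c(OCc3ccccc3)cc2[C@H]2Oc3cc(OCc4ccccc4)ccc3C[C@@H]2OCc2ccccc2)c2ccc(OCc3ccccc3)cc2O1
A3 | alternative 2 | aryl glycidyl ether: pentabenzyl upper flavan whose ring E carries CH[O-3-(benzyloxy)phenyl]–oxiranyl | c1ccccc1COc1ccc(cc1)[C@H]1Oc2cc(OCc3ccccc3)ccc2[C@@H](c2cc(OCc3ccccc3)c(OCc3ccccc3)cc2[C@@H](Oc2cccc(OCc3ccccc3)c2)[C@@H]2CO2)[C@@H]1OCc1ccccc1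
A4 | alternative 2 | hexabenzyl biflavan with free lower C3' hydroxyl | c1ccccc1COc1ccc(cc1)[C@H]1Oc2cc(OCc3ccccc3)ccc2[C@@H](c2cc(OCc3ccccc3)c(OCc3ccccc3)cc2[C@H]2Oc3cc(OCc4ccccc4)ccc3C[C@@H]2O)[C@@H]1OCc1ccccc1
A5 | alternative 3 | o-hydroxybenzhydrol: [4-(benzyloxy)-2-hydroxyphenyl](aryl)methanol, aryl being ring E with the tribenzyl lower flavan (carbinol configuration open) | Oc1cc(OCc2ccccc2)ccc1C(O)c1cc(OCc2ccccc2)c(OCc2ccccc2)cc1[C@H]1Oc2cc(OCc3ccccc3)ccc2C[C@@H]1OCc1ccccc1
A6 | alternative 3 | (E)-2-[4-(benzyloxy)styryl]-4,4,5,5-tetramethyl-1,3,2-dioxaborolane | CC1(C)OB(/C=C/c2ccc(OCc3ccccc3)cc2)OC1(C)C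
A7 | alternative 3 | hexabenzyl biflavan with a pinacol boronate on C3 of the upper pyran | c1ccccc1COc1ccc(cc1)[C@H]1Oc2cc(OCc3ccccc3)ccc2[C@@H](c2cc(OCc3ccccc3)c(OCc3ccccc3)cc2[C@H]2Oc3cc(OCc4ccccc4)ccc3C[C@@H]2OCc2ccccc2)[C@@H]1B1OC(C)(C)C(C)(C)O1
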